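**Retrosynthetic overview**
- The target is a flavone. The last step is global hydrogenolysis of a tetra-O-benzyl flavone (7-OH, 5-OH, 3'-OH and 5'-OH masked as benzyl ethers, the three OMe groups already in place).
- The pyranone (C ring) is the only ring formed. It comes from cyclodehydration of a 2-hydroxyaryl β-diketone, itself made by crossed Claisen condensation of an A-ring acetophenone with a B-ring methyl benzoate.
- The A-ring acetophenone (2-OH, 3,5-di-OMe, 4,6-di-OBn) comes from ring dibromination and twofold Cu-catalysed methoxylation of 2'-hydroxy-4',6'-bis(benzyloxy)acetophenone.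
- The B-ring ester comes from O-benzylation of methyl 3,5-dihydroxy-4-methoxybenzoate.
- Both aromatic rings are bought; only one A-ring OH is free, so the ring closure has a single possible regiochemistry.

Assumption: the target has no stereocentre (it is achiral), so "single enantiomer" needs no stereocontrol; methyl 3,5-dihydroxy-4-methoxybenzoate and 2'-hydroxy-4',6'-bis(benzyloxy)acetophenone are taken as catalogue items.

**Route**

Step 1
Reactants: 1 methyl 3,5-dihydroxy-4-methoxybenzoate
Product: 2 methyl 3,5-bis(benzyloxy)-4-methoxybenzoate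
Conditions: BnBr (2.4 equiv), K2CO3 (3 equiv), DMF, 60 °C
Reagents that add atoms: benzyl bromide, BrCc1ccccc1
Why: Williamson ether synthesis on the two equivalent phenols; the methyl ester and aryl methyl ether are inert to K2CO3/BnBr.

Step 2
Reactants: 3 1-[2,4-bis(benzyloxy)-6-hydroxyphenyl]ethan-1-one (2'-hydroxy-4',6'-bis(benzyloxy)acetophenone)
Product: 4 1-[2,4-bis(benzyloxy)-3,5-dibromo-6-hydroxyphenyl]ethan-1-one
Conditions: NBS (2.1 equiv), MeCN, 0 °C → rt, dark
Reagents that add atoms: N-bromosuccinimide, O=C1CCC(=O)N1Br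
Why: Electrophilic aromatic bromination (SEAr) fills the only two free positions of the phloroglucinol-type ring, which is far more reactive than the benzyl rings or the ketone α-position under non-acidic NBS conditions.

Step 3
Reactants: 4 1-[2,4-bis(benzyloxy)-3,5-dibromo-6-hydroxyphenyl]ethan-1-one
Product: 5 1-[2,4-bis(benzyloxy)-6-hydroxy-3,5-dimethoxyphenyl]ethan-1-one
Conditions: NaOMe (25% in MeOH, 10 equiv), CuBr (0.3 equiv), DMF, 110 °C, N2
Reagents that add atoms: sodium methoxide, C[O-].[Na+]
Why: Copper-catalysed Ullmann-type methoxylation replaces both aryl bromides by OMe (as in bromovanillin → syringaldehyde and iodoacetovanillone → acetosyringone); benzyl ethers and the phenoxide/enolate tolerate the conditions.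

Step 4
Reactants: 5 1-[2,4-bis(benzyloxy)-6-hydroxy-3,5-dimethoxyphenyl]ethan-1-one; 2 methyl 3,5-bis(benzyloxy)-4-methoxybenzoate (1.2 equiv)
Product: 7 5,7-bis(benzyloxy)-2-[3,5-bis(benzyloxy)-4-methoxyphenyl]-6,8-dimethoxy-4H-chromen-4-one, via beta-diketone 6 (not isolated)
Conditions: NaH (4 equiv), THF, reflux; then AcOH (excess), THF distilled off, reflux
Reagents that add atoms: none
Why: Crossed Claisen condensation of the phenoxide/enolate dianion of 5 with ester 2 (driven by deprotonation of diketone 6) is followed by cyclodehydration in the AcOH/NaOAc formed on quenching, through the only free phenol, leaving the benzyl ethers intact; no stereocentre is formed.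

Step 5
Reactants: 7 5,7-bis(benzyloxy)-2-[3,5-bis(benzyloxy)-4-methoxyphenyl]-6,8-dimethoxy-4H-chromen-4-one
Product: 8 5,7-dihydroxy-2-(3,5-dihydroxy-4-methoxyphenyl)-6,8-dimethoxy-4H-chromen-4-one (target, CNP0185233.0)
Conditions: H2 (1 atm), 10% Pd/C, THF/MeOH (1:1), rt
Reagents that add atoms: none
Why: Catalytic hydrogenolysis cleaves all four benzyl ethers while the aryl methyl ethers and the vinylogous-ester C2=C3 bond of the flavone survive at 1 atm and rt; the target is achiral, so no stereocentre needs setting.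

**Compound list**
1 | methyl 3,5-dihydroxy-4-methoxybenzoate | COC(=O)c1cc(O)c(OC)c(O)c1 | starting material
2 | methyl 3,5-bis(benzyloxy)-4-methoxybenzoate | COC(=O)c1cc(OCc2ccccc2)c(OC)c(OCc2ccccc2)c1 | intermediate
3 | 1-[2,4-bis(benzyloxy)-6-hydroxyphenyl]ethan-1-one | CC(=O)c1c(O)cc(OCc2ccccc2)cc1OCc1ccccc1 | starting material
4 | 1-[2,4-bis(benzyloxy)-3,5-dibromo-6-hydroxyphenyl]ethan-1-one | CC(=O)c1c(O)c(Br)c(OCc2ccccc2)c(Br)c1OCc1ccccc1 | intermediate
5 | 1-[2,4-bis(benzyloxy)-6-hydroxy-3,5-dimethoxyphenyl]ethan-1-one | CC(=O)c1c(O)c(OC)c(OCc2ccccc2)c(OC)c1OCc1ccccc1 | intermediate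
6 | 1-[2,4-bis(benzyloxy)-6-hydroxy-3,5-dimethoxyphenyl]-3-[3,5-bis(benzyloxy)-4-methoxyphenyl]propane-1,3-dione | O=C(CC(=O)c1cc(OCc2ccccc2)c(OC)c(OCc2ccccc2)c1)c1c(O)c(OC)c(OCc2ccccc2)c(OC)c1OCc1ccccc1 | intermediate
7 | 5,7-bis(benzyloxy)-2-[3,5-bis(benzyloxy)-4-methoxyphenyl]-6,8-dimethoxy-4H-chromen-4-one | COc1c(OCc2ccccc2)cc(-c2cc(=O)c3c(OCc4ccccc4)c(OC)c(OCc4ccccc4)c(OC)c3o2)cc1OCc1ccccc1 | intermediate
8 | 5,7-dihydroxy-2-(3,5-dihydroxy-4-methoxyphenyl)-6,8-dimethoxy-4H-chromen-4-one | COc1c(O)cc(-c2cc(=O)c3c(O)c(OC)c(O)c(OC)c3o2)cc1O | target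

**Step count**
Total steps: 5. Longest linear sequence: 4 steps (3 → 4 → 5 → 7 → 8); step 1 is a one-step side branch.

**Three steps most likely to fail, with fallbacks**

Step 3 (twofold Ullmann methoxylation). The risks are hydrodebromination, incomplete exchange at the bromide flanked by two benzyloxy groups, and interference from the enolisable ketone and free phenol. The fallback moves the C–O coupling to the flavone stage and sets out from 4. Dibromide 4 is condensed with ester 2 (NaH, THF, reflux) to the β-diketone 1-[2,4-bis(benzyloxy)-3,5-dibromo-6-hydroxyphenyl]-3-[3,5-bis(benzyloxy)-4-methoxyphenyl]propane-1,3-dione F1. This is cyclodehydrated without isolation in AcOH/NaOAc at reflux to 5,7-bis(benzyloxy)-2-[3,5-bis(benzyloxy)-4-methoxyphenyl]-6,8-dibromo-4H-chromen-4-one F2. The methoxylation (NaOMe, CuBr, DMF, 110 °C) is then run on this non-enolisable, phenol-free, electron-poor aryl dibromide, with a short AcOH/NaOAc reflux of the crude to re-close any ring-opened material. It comes back to the route at 7.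

Step 4 (crossed Claisen on a di-ortho-substituted acetophenone, then cyclodehydration). The risks are sluggish C-acylation by the electron-rich ester and incomplete ring closure. The fallback is the chalcone route and sets out from 2 and 5. Ester 2 is reduced (LiAlH4, THF, 0 °C) to [3,5-bis(benzyloxy)-4-methoxyphenyl]methanol F3. This is oxidised (MnO2, CH2Cl2, rt) to 3,5-bis(benzyloxy)-4-methoxybenzaldehyde F4. Claisen–Schmidt condensation with 5 (KOH, EtOH, rt) gives (E)-1-[2,4-bis(benzyloxy)-6-hydroxy-3,5-dimethoxyphenyl]-3-[3,5-bis(benzyloxy)-4-methoxyphenyl]prop-2-en-1-one F5. Oxidative cyclisation (cat. I2, DMSO, 120 °C) then gives the flavone, and the fallback comes back to the route at 7.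

Step 5 (global hydrogenolysis). The risks are over-reduction of the C2=C3 bond to the flavanone, incomplete cleavage of the hindered 5- and 7-benzyl ethers, and catalyst poisoning by traces of Cu or bromide. The fallback is non-reductive and sets out from 7. Lewis-acid debenzylation with BCl3 and pentamethylbenzene as benzyl-cation scavenger (CH2Cl2, −78 °C) cleaves the benzyl ethers while the 6-, 8- and 4'-methyl ethers persist at this temperature. It arrives directly at 8 and makes no new compound (F0).

**Further compounds**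
F1 | step 3 | 1-[2,4-bis(benzyloxy)-3,5-dibromo-6-hydroxyphenyl]-3-[3,5-bis(benzyloxy)-4-methoxyphenyl]propane-1,3-dione | O=C(CC(=O)c1cc(OCc2ccccc2)c(OC)c(OCc2ccccc2)c1)c1c(O)c(Br)c(OCc2ccccc2)c(Br)c1OCc1ccccc1
F2 | step 3 | 5,7-bis(benzyloxy)-2-[3,5-bis(benzyloxy)-4-methoxyphenyl]-6,8-dibromo-4H-chromen-4-one | COc1c(OCc2ccccc2)cc(-c2cc(=O)c3c(OCc4ccccc4)c(Br)c(OCc4ccccc4)c(Br)c3o2)cc1OCc1ccccc1
F3 | step 4 | [3,5-bis(benzyloxy)-4-methoxyphenyl]methanol | COc1c(OCc2ccccc2)cc(CO)cc1OCc1ccccc1
F4 | step 4 | 3,5-bis(benzyloxy)-4-methoxybenzaldehyde | COc1c(OCc2ccccc2)cc(C=O)cc1OCc1ccccc1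
F5 | step 4 | (E)-1-[2,4-bis(benzyloxy)-6-hydroxy-3,5-dimethoxyphenyl]-3-[3,5-bis(benzyloxy)-4-methoxyphenyl]prop-2-en-1-one | O=C(/C=C/c1cc(OCc2ccccc2)c(OC)c(OCc2ccccc2)c1)c1c(O)c(OC)c(OCc2ccccc2)c(OC)c1OCc1ccccc1
F0 | step 5 | none | none
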